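A leftover starts us: the late readings of the violet run hold 51.5 % of its substrate, and those of the amber run hold 32.7 %.

| flask | substrate | partner | reagent | capture agent | remark | time |
|---|---|---|---|---|---|---|
| blue | 0.0050 M (fed, over 15 s) | 0.011 M | 0.012 M | 1 mM | run made earlier; the fed solution adds 0.10 times the starting volume |  |
| violet | 0.020 M (fed, over 15 s) | 0.011 M | 0.012 M | 1 mM | run made earlier; the fed solution adds 0.10 times the starting volume |  |
| amber | 0.010 M (fed, over 15 s) | 0.017 M | 0.012 M | 1 mM | run made earlier; the fed solution adds 0.10 times the starting volume |  |
| flask | 0.010 M (fed, over 15 s) | 0.0110 M | 0.0120 M | 1.00 mM | the fed solution adds 0.10 times the starting volume | 1.0 h |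

- blue (time / min: target / %, substrate / %): 4.00: 19, 19; 6.00: 23, 15; 12.0: 38, 7; 20.0: 40, 5; 40.0: 39, 1; 60.0: 37, 4
- violet (time / min: target / %, substrate / %): 4.00: 3, 53; 6.00: 4, 50; 12.0: 8, 52; 20.0: 9, 53; 40.0: 6, 51; 60.0: 6, 50
- amber (time / min: target / %, substrate / %): 4.00: 13, 38; 8.00: 19, 33; 15.0: 26, 30; 30.0: 22, 35; 60.0: 20, 33

(readings scatter by 1.5 percentage points)

- the moment within 1.0 h at which there is most target
- the amount of target, in percent of the substrate charged, at that time
- the first time at which target reaches 16 %, in the same percent

- every charge counts on the volume at the start, and the solution that is fed holds the whole dose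
- the numbers in the tables scatter by 1.5 percentage points (one standard deviation)

1. We assume that substrate and partner, in each run, share the whole reagent charge, each taking it at a rate in proportion to its own amount and to the reagent present. Then the logarithm of substrate's fraction left, divided by that of partner's fraction left, is a constant, the selectivity factor s.

2. Read from those scattered leftovers, violet gives 2.83 and amber 3.02, so we take s as 2.92.

3. The flask has two ends. If substrate took reagent first, none of it would remain and partner would keep 81.8 %. If s were 1, both would keep 42.9 %. Our s stands above 1, so by this reckoning the flask lies between the two ends.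

4. To join the ends, we start with partner's fraction left at 0.7, raise it to the power s for substrate, and correct once so that the two shares add up to the reagent. By this reckoning the flask's partner keeps 61.3 % and its substrate 24.0 %.

5. The partner we reckon taken in the flask lies between the amounts reckoned for violet and amber. Interpolating the highest target readings of those two runs, taken as amounts, on it, we expect 23.3 % of the flask's charge as its highest target.

6. The forecast, reasoning that “partner probably also consumes reagent”, gives 20 % (17.5 % to 23.5 %) at 0.3 h, less than our figure, and puts the first 16 % at 0.175 h.

7. The flask peaks at 23.0 % at 0.266 h and reaches 16 % at 0.0988 h, 1.77 times sooner than the forecast.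

    substrate + reagent → open intermediate (k = 1.34 /M/s)
    reagent + partner → second intermediate (k = 0.408 /M/s)
    open intermediate + second intermediate → target (k = 0.658 /M/s)
    2 second intermediate → homo product (k = 0.256 /M/s)
    open intermediate + capture agent → trapped intermediate (k = 5.10 /M/s)
    target ⇌ isomer of the product (K = 0.873, k = 5.81 × 10⁻⁴ /s)

8. At 0.500 h the flask holds 0 % of its reagent, 22.5 % of its substrate and 61.3 % of its partner, beside our 24.0 % and 61.3 %. At 0.9126 min the half-life of substrate by its step with reagent is 1.5 min, and that of partner 4.97 min, longer by a factor of 3.31. For the neighbour charged with 0.027 M of partner, s and the same single correction give substrate left at 45.1 %, and at 1.00 h that flask holds 45.1 %.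

The earlier runs and the new flask stem from a simulated flask with made-up constants; scatter was added.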